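Target 32 is a heliangolide. Its ten-membered carbocycle (C1–C10, with a C1–C10 oxirane and a 4Z alkene) is trans-fused at C6–C7 to an α-methylene-γ-butyrolactone (ring O–C6–C7–C11–C12, exocyclic C11=C13). The endgame is esterification at O8 with inversion, C1=C10 epoxidation and desilylation.
Enabling feature: C13=C11–C7–C8–O is a homoallylic alcohol whose allyl part lies in the lactone ring. The C7–C8 bond is therefore the retron of an SE2' carbonyl allylation, and cutting it opens the carbocycle to the acyclic ω-formyl α-(bromomethyl)butenolide 26.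
26 comes from a Nozaki–Hiyama–Kishi union at C3–C4 of iodoalkenyl butenolide 11 with aldehyde 18, followed by a CBS reduction that sets C3.
11 comes from an enynol by lipase resolution (sets C6), directed hydroalumination–iodination (sets 4Z) and acrylate ring-closing metathesis. 18 comes from but-3-yn-1-ol by carboalumination (sets 1(10)E) and oxirane opening.
Ring order: butenolide (step 6), ten-membered carbocycle (step 17), oxirane (step 19).

Key step: step 17

Remark on the chemistry: from compound 19 on, carbons carry germacranolide numbers. C1–C10 is the later carbocycle, C11/C12/C13 are the lactone α-carbon, carbonyl and methylene, C14 is the methyl on C10, and C15 is the CH2O on C4. α/β refer to the usual drawing with H7 α. "7,8-seco-butenolide" means the open chain with a C7=C11 butenolide. TBS = tert-butyldimethylsilyl, PMB = 4-methoxybenzyl.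

Step 1
Reactants: 1 tert-butyldimethyl(prop-2-yn-1-yloxy)silane; 2 acrolein
Product: 4 (±)-6-(TBSO)hex-1-en-4-yn-3-ol, via lithium acetylide 3 (not isolated)
Conditions: n-BuLi, THF, −78 °C; then 2, −78 °C; H2O
Reagents that add atoms: none
Why: Carbonyl alkynylation: the lithium acetylide 3 adds 1,2 to the enal at low temperature and gives the racemic carbinol carbon that becomes C6.

Step 2
Reactants: 4 (±)-6-(TBSO)hex-1-en-4-yn-3-ol
Product: 5 (S)-6-(TBSO)hex-1-en-4-yn-3-ol
Conditions: Novozym 435 (immobilised Candida antarctica lipase B), vinyl acetate, hexane, 30 °C, stopped near half conversion; chromatography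
Reagents that add atoms: none
Why: Lipase-catalysed kinetic resolution by acyl transfer: following the Kazlauskas rule (long silyloxypropynyl arm large, vinyl arm medium) the R alcohol is acetylated and the S alcohol 5 stays behind, which sets C6.

Step 3
Reactants: 5 (S)-6-(TBSO)hex-1-en-4-yn-3-ol
Product: 7 (3S,4Z)-6-(TBSO)-5-iodohexa-1,4-dien-3-ol, via cyclic alkenylaluminate 6 (not isolated)
Conditions: NaAlH2(OCH2CH2OMe)2, THF, 0 °C; then I2, −78 to 0 °C; H2O
Reagents that add atoms: iodine, [I][I]
Why: Hydroxyl-directed trans-hydroalumination of a propargylic alcohol followed by iodinolysis with retention: hydride goes to C5 and aluminium to C4 inside the five-membered ate complex 6, so iodine ends cis to C6 and the later 4Z geometry is fixed.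

Step 4
Reactants: 8 2-(bromomethyl)acrylic acid
Product: 9 2-{[(4-methoxybenzyl)oxy]methyl}acrylic acid
Conditions: 4-methoxybenzyl alcohol, NaH (2.2 equiv), THF, 0 °C to rt; then 1 M HCl
Reagents that add atoms: 4-methoxybenzyl alcohol, COc1ccc(CO)cc1
Why: Williamson-type etherification: the alkoxide displaces the doubly activated allylic bromide of the carboxylate salt, and the direct and the allylic-shift pathways lead to the same ether.

Step 5
Reactants: 7 (3S,4Z)-6-(TBSO)-5-iodohexa-1,4-dien-3-ol; 9 2-{[(4-methoxybenzyl)oxy]methyl}acrylic acid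
Product: 10 (3S,4Z)-6-(TBSO)-5-iodohexa-1,4-dien-3-yl 2-{[(4-methoxybenzyl)oxy]methyl}acrylate
Conditions: DCC, DMAP (cat.), CH2Cl2, 0 °C to rt
Reagents that add atoms: none
Why: Steglich esterification acylates the secondary bis-allylic alcohol under neutral conditions without touching the C6–O bond, so the configuration is kept.

Step 6
Reactants: 10 (3S,4Z)-6-(TBSO)-5-iodohexa-1,4-dien-3-yl 2-{[(4-methoxybenzyl)oxy]methyl}acrylate
Product: 11 (5S)-5-[(1Z)-3-(TBSO)-2-iodoprop-1-en-1-yl]-3-[(PMBO)methyl]furan-2(5H)-one
Conditions: second-generation Hoveyda–Grubbs catalyst (5 mol %), toluene, 80 °C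
Reagents that add atoms: none
Why: Ring-closing metathesis of the vinyl group with the 1,1-disubstituted acrylate closes the five-membered butenolide and expels ethene, while the trisubstituted iodoalkene is too hindered to take part.

Step 7
Reactants: 12 but-3-yn-1-ol
Product: 13 1-[(but-3-yn-1-yloxy)methyl]-4-methoxybenzene
Conditions: NaH, 4-methoxybenzyl chloride, Bu4NI (cat.), THF–DMF, 0 °C to rt
Reagents that add atoms: 4-methoxybenzyl chloride, COc1ccc(CCl)cc1
Why: Williamson etherification of a primary alcohol; the alkoxide forms well before the alkyne C–H is touched.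

Step 8
Reactants: 13 1-[(but-3-yn-1-yloxy)methyl]-4-methoxybenzene; 14 oxirane
Product: 17 (3E)-6-(PMBO)-4-methylhex-3-en-1-ol, via alkenyldimethylalane 15 (not isolated), via lithium alkenylalanate 16 (not isolated)
Conditions: Me3Al, Cp2ZrCl2 (cat.), CH2Cl2, 0 °C to rt; n-BuLi, THF–hexane, −78 to 0 °C; then 14, 0 °C; H2O
Reagents that add atoms: trimethylaluminium, C[Al](C)C
Why: Negishi zirconium-catalysed carboalumination adds methyl and aluminium syn and regioselectively (methyl to the inner carbon), which fixes the 1(10)E geometry, and the more nucleophilic ate complex 16 then opens oxirane with retention at the alkenyl carbon.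

Step 9
Reactants: 17 (3E)-6-(PMBO)-4-methylhex-3-en-1-ol
Product: 18 (3E)-6-(PMBO)-4-methylhex-3-enal
Conditions: DMP, CH2Cl2, 0 °C
Reagents that add atoms: none
Why: Dess–Martin oxidation works under near-neutral, non-enolising conditions, so the β,γ-alkene should not move into conjugation.

Step 10
Reactants: 11 (5S)-5-[(1Z)-3-(TBSO)-2-iodoprop-1-en-1-yl]-3-[(PMBO)methyl]furan-2(5H)-one; 18 (3E)-6-(PMBO)-4-methylhex-3-enal
Product: 20 7,8-seco-butenolide carbinol (3RS;6R;1(10)E;4Z;8-OPMB;13-OPMB;15-OTBS), via alkenylchromium dichloride 19 (not isolated)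
Conditions: CrCl2 (excess), NiCl2 (cat.), DMSO, rt; H2O
Reagents that add atoms: none
Why: Nozaki–Hiyama–Kishi coupling: zerovalent nickel inserts into the C4–I bond, transmetalation to trivalent chromium gives 19 with retention of the alkene geometry, and this mild nucleophile adds only to the aldehyde while lactone, silyl and benzyl ethers stay untouched; C3 forms without control and is reset in steps 11 and 12.

Step 11
Reactants: 20 7,8-seco-butenolide carbinol (3RS)
Product: 21 7,8-seco-butenolide 3-ketone (6R;1(10)E;4Z;8-OPMB;13-OPMB;15-OTBS)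
Conditions: DMP, CH2Cl2, 0 °C to rt
Reagents that add atoms: none
Why: Dess–Martin oxidation converts both C3 epimers into one cross-conjugated enone and leaves the 4Z geometry and C6 untouched.

Step 12
Reactants: 21 7,8-seco-butenolide 3-ketone
Product: 22 7,8-seco-butenolide (3S)-carbinol (3S;6R;1(10)E;4Z;8-OPMB;13-OPMB;15-OTBS)
Conditions: (R)-2-methyl-CBS-oxazaborolidine (cat.), catecholborane, toluene, −78 °C; H2O
Reagents that add atoms: none
Why: Corey–Bakshi–Shibata reduction: the branched alkenyl arm (C4) acts as the large and the C2 methylene as the small substituent, so the R catalyst should deliver hydride to give the 3S carbinol under reagent control, and catecholborane at low temperature spares the alkenes and the lactone.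

Step 13
Reactants: 22 7,8-seco-butenolide (3S)-carbinol
Product: 23 7,8-seco-butenolide 3,15-bis-TBS ether (3S;6R;8-OPMB;13-OPMB)
Conditions: TBSCl, imidazole, DMF, rt
Reagents that add atoms: tert-butyldimethylsilyl chloride, CC(C)(C)[Si](C)(C)Cl
Why: Standard silylation with imidazole as a weak base protects O3 and avoids the stronger base and silyl triflate combination that could turn the butenolide into a silyloxyfuran.

Step 14
Reactants: 23 7,8-seco-butenolide 3,15-bis-TBS ether
Product: 24 7,8-seco-butenolide 8,13-diol (3S;6R;3,15-bis-OTBS)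
Conditions: DDQ, CH2Cl2–pH 7 buffer, 0 °C
Reagents that add atoms: none
Why: Oxidative cleavage of 4-methoxybenzyl ethers by DDQ (hydride abstraction then hydrolysis) frees O8 and O13 together and spares silyl ethers, alkenes and the lactone.

Step 15
Reactants: 24 7,8-seco-butenolide 8,13-diol
Product: 25 13-bromo-7,8-seco-butenolide 8-alcohol (3S;6R;3,15-bis-OTBS)
Conditions: NBS, Me2S, CH2Cl2, −20 °C; then 24, −20 to 0 °C; H2O
Reagents that add atoms: N-bromosuccinimide, O=C1CCC(=O)N1Br
Why: Corey–Kim-type halogenation: both hydroxyls form alkoxysulfonium salts but only the activated allylic C13 centre is displaced by bromide at this temperature, and the saturated C8 salt reverts to the alcohol on aqueous work-up.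

Step 16
Reactants: 25 13-bromo-7,8-seco-butenolide 8-alcohol
Product: 26 13-bromo-7,8-seco-butenolide 8-aldehyde (3S;6R;1(10)E;4Z;3,15-bis-OTBS)
Conditions: DMP, CH2Cl2, 0 °C; used at once
Reagents that add atoms: none
Why: Dess–Martin oxidation is neutral and amine-free, so the allylic bromide survives and the β,γ-unsaturated aldehyde should not isomerise.

Step 17
Reactants: 26 13-bromo-7,8-seco-butenolide 8-aldehyde
Product: 28 (3S,6R,7R,8S)-3,15-bis(TBSO)-8α-hydroxygermacra-1(10)E,4Z,11(13)-trien-12,6-olide, via allylchromium dichloride 27 (not isolated)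
Conditions: CrCl2 (excess), dry DMF, rt, slow addition of 26 by syringe pump to about 1 mM final concentration; H2O
Reagents that add atoms: none
Why: Divalent chromium reduces the activated allylic C13–Br bond of 26 by two one-electron transfers to the η1-allylchromium 27, which adds to the tethered C8 aldehyde by SE2' through a six-membered Zimmerman–Traxler array, so that C7–C8 forms while the ring C7=C11 bond moves out to C11=C13 and unveils the α-methylene lactone. The closest known reaction types are the Nozaki–Hiyama allylation macrocyclisation of ω-formyl 2-(bromomethyl)acrylates to ten-membered carbocycles and the intermolecular Barbier allylation of aldehydes with α-(bromomethyl)butenolides. The ten-membered carbocycle closes in a 10-exo-trig mode at the carbonyl carbon, helped by the turn of the 4Z alkene, the rigid 1(10)E alkene and allylic 1,3-strain at C3 and C6, which leave few free rotors between C5 and C9. C7 is controlled by C6: the aldehyde should reach the butenolide face opposite to the C5 chain, because only the trans fusion lets the C5–C6–C7–C8 segment adopt the wide torsion a cyclodecadiene needs, whereas cis delivery would nearly eclipse it. C8 is controlled by the chair: the lactone ring locks C6 trans to C13 (an E-type allylmetal), chromium sits on the open H7 side, the C9 tether lies equatorial (anti to C11) and the carbonyl oxygen points to chromium, which should give the 7,8-anti, 8α (8S) alcohol. The step needs γ- over α-attack and ring closure over oligomerisation and protonolysis; chromium residing on the primary C13 secures the first, slow addition into excess dry CrCl2 at high dilution the second, and silyl ethers, lactone and unactivated alkenes are inert to CrCl2.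

Step 18
Reactants: 28 8α-hydroxy macrocycle; 29 methacrylic acid
Product: 30 (3S,6R,7R,8R)-3,15-bis(TBSO)-8β-(methacryloyloxy)germacra-1(10)E,4Z,11(13)-trien-12,6-olide
Conditions: PPh3, DIAD, toluene, 0 °C to rt
Reagents that add atoms: none
Why: Mitsunobu esterification displaces the 8α-oxyphosphonium group by methacrylate with SN2 inversion, so acylation and correction of C8 to 8β (8R) happen in one operation, and in the expected conformer H7 is not antiperiplanar to the leaving group, which should hold back elimination.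

Step 19
Reactants: 30 8β-methacrylate macrocycle
Product: 31 (1R,3S,6R,7R,8R,10R)-3,15-bis(TBSO)-1β,10α-epoxy-8β-(methacryloyloxy)germacra-4Z,11(13)-dien-12,6-olide
Conditions: DMDO (1 equiv), acetone–CH2Cl2, −40 to 0 °C
Reagents that add atoms: dimethyldioxirane, CC1(C)OO1
Why: Electrophilic dioxirane epoxidation picks the only electron-rich alkene (C4=C5 carries three allylic oxygens and two silyl shields, C11=C13 and the methacrylate are electron-poor) and should strike the outer face of the E alkene in the conformer with C14 on the β face, giving the trans 1β,10α (1R,10R) oxirane by stereospecific syn addition.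

Step 20
Reactants: 31 bis-silylated epoxide
Product: 32 target CNP0496616.1, (1R,3S,6R,7R,8R,10R)-1β,10α-epoxy-3β,15-dihydroxy-8β-(methacryloyloxy)germacra-4Z,11(13)-dien-12,6-olide
Conditions: Et3N·3HF, MeCN–THF, 0 °C to rt
Reagents that add atoms: none
Why: Fluoride-driven desilylation with a nearly neutral HF source removes both silyl ethers without opening the oxirane, cleaving the esters or adding to the two acrylate units.

Compound list
1 | tert-butyldimethyl(prop-2-yn-1-yloxy)silane | C#CCO[Si](C)(C)C(C)(C)C | starting material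
2 | acrolein | C=CC=O | starting material
3 | lithium acetylide of 1 | [Li]C#CCO[Si](C)(C)C(C)(C)C | intermediate
4 | (±)-6-(TBSO)hex-1-en-4-yn-3-ol | C=CC(O)C#CCO[Si](C)(C)C(C)(C)C | intermediate
5 | (S)-6-(TBSO)hex-1-en-4-yn-3-ol | C=C[C@H](O)C#CCO[Si](C)(C)C(C)(C)C | intermediate
6 | sodium cyclic alkenylaluminate (O6 and C4 bound to aluminium, two 2-methoxyethoxy ligands) | [Na+].C=C[C@H]1C=C(CO[Si](C)(C)C(C)(C)C)[Al-](OCCOC)(OCCOC)O1 | intermediate
7 | (3S,4Z)-6-(TBSO)-5-iodohexa-1,4-dien-3-ol | C=C[C@H](O)/C=C(\I)CO[Si](C)(C)C(C)(C)C | intermediate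
8 | 2-(bromomethyl)acrylic acid | C=C(CBr)C(=O)O | starting material
9 | 2-{[(4-methoxybenzyl)oxy]methyl}acrylic acid | C=C(COCc1ccc(OC)cc1)C(=O)O | intermediate
10 | (3S,4Z)-6-(TBSO)-5-iodohexa-1,4-dien-3-yl 2-{[(4-methoxybenzyl)oxy]methyl}acrylate | C=C[C@H](OC(=O)C(=C)COCc1ccc(OC)cc1)/C=C(\I)CO[Si](C)(C)C(C)(C)C | intermediate
11 | (5S)-5-[(1Z)-3-(TBSO)-2-iodoprop-1-en-1-yl]-3-[(PMBO)methyl]furan-2(5H)-one | COc1ccc(COCC2=C[C@@H](/C=C(\I)CO[Si](C)(C)C(C)(C)C)OC2=O)cc1 | intermediate
12 | but-3-yn-1-ol | C#CCCO | starting material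
13 | 1-[(but-3-yn-1-yloxy)methyl]-4-methoxybenzene | C#CCCOCc1ccc(OC)cc1 | intermediate
14 | oxirane | C1CO1 | starting material
15 | (E)-alkenyldimethylalane from 13 | COc1ccc(COCC/C(C)=C/[Al](C)C)cc1 | intermediate
16 | lithium (E)-alkenyl(butyl)dimethylalanate | [Li+].CCCC[Al-](C)(C)/C=C(C)/CCOCc1ccc(OC)cc1 | intermediate
17 | (3E)-6-(PMBO)-4-methylhex-3-en-1-ol | COc1ccc(COCC/C(C)=C/CCO)cc1 | intermediate
18 | (3E)-6-(PMBO)-4-methylhex-3-enal | COc1ccc(COCC/C(C)=C/CC=O)cc1 | intermediate
19 | alkenylchromium dichloride from 11 (chromium on C4, cis to C6) | COc1ccc(COCC2=C[C@@H](/C=C(\[Cr](Cl)Cl)CO[Si](C)(C)C(C)(C)C)OC2=O)cc1 | intermediate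
20 | 7,8-seco-butenolide carbinol, both C3 epimers, 6R, 1(10)E, 4Z, 8-OPMB, 13-OPMB, 15-OTBS | COc1ccc(COCC/C(C)=C/CC(O)/C(CO[Si](C)(C)C(C)(C)C)=C\[C@@H]2C=C(COCc3ccc(OC)cc3)C(=O)O2)cc1 | intermediate
21 | 7,8-seco-butenolide 3-ketone, 6R, 1(10)E, 4Z | COc1ccc(COCC/C(C)=C/CC(=O)/C(CO[Si](C)(C)C(C)(C)C)=C\[C@@H]2C=C(COCc3ccc(OC)cc3)C(=O)O2)cc1 | intermediate
22 | 7,8-seco-butenolide (3S)-carbinol, 3S, 6R | COc1ccc(COCC/C(C)=C/C[C@H](O)/C(CO[Si](C)(C)C(C)(C)C)=C\[C@@H]2C=C(COCc3ccc(OC)cc3)C(=O)O2)cc1 | intermediate
23 | 7,8-seco-butenolide 3,15-bis-TBS ether, 3S, 6R, 8-OPMB, 13-OPMB | COc1ccc(COCC/C(C)=C/C[C@H](O[Si](C)(C)C(C)(C)C)/C(CO[Si](C)(C)C(C)(C)C)=C\[C@@H]2C=C(COCc3ccc(OC)cc3)C(=O)O2)cc1 | intermediate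
24 | 7,8-seco-butenolide 8,13-diol, 3S, 6R | OCC/C(C)=C/C[C@H](O[Si](C)(C)C(C)(C)C)/C(CO[Si](C)(C)C(C)(C)C)=C\[C@@H]1C=C(CO)C(=O)O1 | intermediate
25 | 13-bromo-7,8-seco-butenolide 8-alcohol, 3S, 6R | OCC/C(C)=C/C[C@H](O[Si](C)(C)C(C)(C)C)/C(CO[Si](C)(C)C(C)(C)C)=C\[C@@H]1C=C(CBr)C(=O)O1 | intermediate
26 | 13-bromo-7,8-seco-butenolide 8-aldehyde, 3S, 6R, 1(10)E, 4Z | O=CC/C(C)=C/C[C@H](O[Si](C)(C)C(C)(C)C)/C(CO[Si](C)(C)C(C)(C)C)=C\[C@@H]1C=C(CBr)C(=O)O1 | intermediate
27 | allylchromium dichloride from 26 (chromium on C13) | O=CC/C(C)=C/C[C@H](O[Si](C)(C)C(C)(C)C)/C(CO[Si](C)(C)C(C)(C)C)=C\[C@@H]1C=C(C[Cr](Cl)Cl)C(=O)O1 | intermediate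
28 | (3S,6R,7R,8S)-3,15-bis(TBSO)-8α-hydroxygermacra-1(10)E,4Z,11(13)-trien-12,6-olide | O[C@H]1C/C(C)=C/C[C@H](O[Si](C)(C)C(C)(C)C)/C(CO[Si](C)(C)C(C)(C)C)=C\[C@H]2OC(=O)C(=C)[C@@H]21 | intermediate
29 | methacrylic acid | C=C(C)C(=O)O | starting material
30 | (3S,6R,7R,8R)-3,15-bis(TBSO)-8β-(methacryloyloxy)germacra-1(10)E,4Z,11(13)-trien-12,6-olide | C=C(C)C(=O)O[C@@H]1C/C(C)=C/C[C@H](O[Si](C)(C)C(C)(C)C)/C(CO[Si](C)(C)C(C)(C)C)=C\[C@H]2OC(=O)C(=C)[C@@H]21 | intermediate
31 | (1R,3S,6R,7R,8R,10R)-3,15-bis(TBSO)-1β,10α-epoxy-8β-(methacryloyloxy)germacra-4Z,11(13)-dien-12,6-olide | C=C(C)C(=O)O[C@@H]1C[C@@]2(C)O[C@@H]2C[C@H](O[Si](C)(C)C(C)(C)C)/C(CO[Si](C)(C)C(C)(C)C)=C\[C@H]2OC(=O)C(=C)[C@@H]21 | intermediate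
32 | CNP0496616.1, (1R,3S,6R,7R,8R,10R)-1β,10α-epoxy-3β,15-dihydroxy-8β-(methacryloyloxy)germacra-4Z,11(13)-dien-12,6-olide | C=C(C)C(=O)O[C@@H]1C[C@@]2(C)O[C@@H]2C[C@H](O)/C(CO)=C\[C@H]2OC(=O)C(=C)[C@@H]21 | target

Total step count: 20. Longest linear sequence: 16 (steps 1, 2, 3, 5, 6 and 10 to 20).

Steps most likely to fail

Step 17. Intermolecular addition (oligomerisation) and protonolysis of the allylchromium may outrun closure of the strained ring, and the aldehyde may drift into conjugation during the long addition.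
- The fallback sets out from 25 and replaces the transient organochromium by a preformed, isolable allylboronate.
- Borylation under zerovalent palladium catalysis (Pd2(dba)3, B2pin2, toluene) should give the 13-(pinacolboryl) seco-butenolide 8-alcohol F1.
- Dess–Martin oxidation should give the 13-(pinacolboryl) seco-butenolide 8-aldehyde F2. This compound can be handled because ester-substituted allylboronates add only slowly at room temperature.
- Heating at true high dilution in toluene, or catalysis by Sc(OTf)3, should close the ring by allylboration through the same chair to the macrocyclic 8α-O-pinacolborate F3.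
- Aqueous work-up of F3 returns the route to 28.

Step 18. The displacement at the hindered ring carbinol may be slow, so elimination toward C9 or C7 or acyl transfer with retention could take over.
- The fallback sets out from 28 and inverts C8 by a redox sequence.
- Dess–Martin oxidation should give the macrocyclic 8-ketone F4.
- F4 is reduced at once under Luche conditions (NaBH4, CeCl3, MeOH, −78 °C). Hydride should enter from the open H7 side, anti to C6 in the Felkin–Anh sense, to give the macrocyclic 8β-alcohol F5.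
- Acylation with methacrylic anhydride (Et3N, DMAP cat., CH2Cl2) returns the route to 30.

Step 19. Facial selectivity may be poor if the conformer with C14 on the α face is populated, and slow over-oxidation at C4=C5 may set in.
- The fallback sets out from 30 and comes back at 31.
- It replaces substrate control by catalyst control: a Shi epoxidation with the D-fructose-derived ketone, KHSO5 (as Oxone) and K2CO3 buffer in MeCN–dimethoxymethane–water at 0 °C.
- The spiro transition state of this catalyst delivers the R,R oxirane on E-trisubstituted alkenes. Because the two planar-chiral conformers of the E alkene interconvert, the catalyst can select the matching one.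
- This fallback makes no new compound (F0).

Further compounds
F1 | step 17 | 13-(pinacolboryl) seco-butenolide 8-alcohol (3S, 6R) | OCC/C(C)=C/C[C@H](O[Si](C)(C)C(C)(C)C)/C(CO[Si](C)(C)C(C)(C)C)=C\[C@@H]1C=C(CB2OC(C)(C)C(C)(C)O2)C(=O)O1
F2 | step 17 | 13-(pinacolboryl) seco-butenolide 8-aldehyde (3S, 6R) | O=CC/C(C)=C/C[C@H](O[Si](C)(C)C(C)(C)C)/C(CO[Si](C)(C)C(C)(C)C)=C\[C@@H]1C=C(CB2OC(C)(C)C(C)(C)O2)C(=O)O1
F3 | step 17 | macrocyclic 8α-O-pinacolborate of 28 | CC1(C)OB(O[C@H]2C/C(C)=C/C[C@H](O[Si](C)(C)C(C)(C)C)/C(CO[Si](C)(C)C(C)(C)C)=C\[C@H]3OC(=O)C(=C)[C@@H]32)OC1(C)C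
F4 | step 18 | macrocyclic 8-ketone (3S, 6R, 7S) | O=C1C/C(C)=C/C[C@H](O[Si](C)(C)C(C)(C)C)/C(CO[Si](C)(C)C(C)(C)C)=C\[C@H]2OC(=O)C(=C)[C@@H]21
F5 | step 18 | macrocyclic 8β-alcohol (3S, 6R, 7R, 8R) | O[C@@H]1C/C(C)=C/C[C@H](O[Si](C)(C)C(C)(C)C)/C(CO[Si](C)(C)C(C)(C)C)=C\[C@H]2OC(=O)C(=C)[C@@H]21
F0 | step 19 | none | none
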